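**Retrosynthetic overview**

1. The target is a scopoletin whose C3 is joined through oxygen to C7' of a second scopoletin (unit B). In unit A the ring oxygen O1 and the methine C4 sit on the adjacent benzo carbons C8a and C4a, so these two carbons are treated as an aryne that takes O1 and C4 together from one molecule of dimethylformamide.
2. C2 and C3, with the C3–O–C7' ether already in place, come from the ketene silyl acetal of ethyl (scopoletin-7-yloxy)acetate. One three-component annulation forms O1–C8a, C4–C4a, C3–C4 and O1–C2 and closes the pyranone ring of unit A.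
3. A bromine at C5, beside C4a, fixes the direction of addition to the aryne. It is removed at the end together with the benzyl group on O7.
4. The aryne precursor is a 2-bromo-6-(trimethylsilyl)aryl triflate, made from O-benzylvanillin by Dakin oxidation, iodination, bromination, O-silylation and iodine–lithium exchange with O-to-C silyl shift and triflation.
5. Ring order: both rings of unit B are bought as scopoletin, the benzene ring of unit A comes from vanillin, and the pyranone ring of unit A is the only ring formed (step 8).

Key step: step 8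

Remarks on the chemistry: the target has no stereocentre. The ketene silyl acetal is used as a mixture of double-bond isomers, and the benzoxete, the open adduct and the aminodihydrocoumarin of the key step are racemic or diastereomeric mixtures that converge on one product, so their SMILES carry no stereodescriptors. The aryne precursor carries the triflate beside bromine and the silyl group on the other aryne carbon; fluoride gives the same 3-bromoaryne from either arrangement, and this one is reached from a 2-bromo-6-iodophenol without metalation next to a halogen.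

**Route**

Step 1
Reactants: 1 4-(benzyloxy)-3-methoxybenzaldehyde (O-benzylvanillin)
Product: 3 4-(benzyloxy)-3-methoxyphenol, via aryl formate 2 (not isolated)
Conditions: mCPBA, CH2Cl2, rt; then K2CO3 (cat.), MeOH, rt
Reagents that add atoms: mCPBA (3-chloroperoxybenzoic acid), OOC(=O)c1cccc(Cl)c1
Why: Baeyer–Villiger (Dakin-type) oxidation, in which the electron-rich aryl group migrates to oxygen to give the formate, which methanolysis converts to the phenol.

Step 2
Reactants: 3 4-(benzyloxy)-3-methoxyphenol
Product: 4 4-(benzyloxy)-2-iodo-5-methoxyphenol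
Conditions: NIS, TsOH·H2O (cat.), MeCN, 0 °C
Reagents that add atoms: N-iodosuccinimide, O=C1CCC(=O)N1I
Why: Electrophilic aromatic iodination at the carbon ortho to the hydroxyl and para to the methoxy group, the most activated and least hindered position of the ring.

Step 3
Reactants: 4 4-(benzyloxy)-2-iodo-5-methoxyphenol
Product: 5 4-(benzyloxy)-2-bromo-6-iodo-3-methoxyphenol
Conditions: NBS, i-Pr2NH (cat.), CH2Cl2, 0 °C
Reagents that add atoms: N-bromosuccinimide, O=C1CCC(=O)N1Br
Why: Amine-catalysed ortho-bromination of a phenol at the only free position ortho to the hydroxyl, which is also ortho to the methoxy group, while the remaining CH is activated only by the benzyloxy group.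

Step 4
Reactants: 5 4-(benzyloxy)-2-bromo-6-iodo-3-methoxyphenol
Product: 6 [4-(benzyloxy)-2-bromo-6-iodo-3-methoxyphenoxy]trimethylsilane
Conditions: HMDS, THF, 70 °C; evaporate, use crude
Reagents that add atoms: hexamethyldisilazane, C[Si](C)(C)N[Si](C)(C)C
Why: O-silylation of the phenol by the disilazane with loss of ammonia, the usual first stage of an o-silylaryl triflate synthesis.

Step 5
Reactants: 6 [4-(benzyloxy)-2-bromo-6-iodo-3-methoxyphenoxy]trimethylsilane
Product: 9 4-(benzyloxy)-2-bromo-3-methoxy-6-(trimethylsilyl)phenyl trifluoromethanesulfonate, via aryllithium 7 (not isolated), via lithium phenoxide 8 (not isolated)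
Conditions: n-BuLi (1.05 equiv), THF, −100 to −78 °C; then Tf2O, −78 to 0 °C
Reagents that add atoms: trifluoromethanesulfonic anhydride, O=S(=O)(OS(=O)(=O)C(F)(F)F)C(F)(F)F
Why: Iodine–lithium exchange, much faster than bromine–lithium exchange, gives an aryllithium that takes the silyl group from the neighbouring oxygen (retro-Brook 1,3-shift), and the phenoxide so formed is O-triflated.

Step 6
Reactants: 10 scopoletin (7-hydroxy-6-methoxy-2H-chromen-2-one), 11 ethyl bromoacetate
Product: 12 ethyl 2-[(6-methoxy-2-oxo-2H-chromen-7-yl)oxy]acetate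
Conditions: K2CO3, acetone, reflux
Reagents that add atoms: none
Why: Williamson ether synthesis of the phenoxide with a reactive primary α-bromo ester.

Step 7
Reactants: 12 ethyl 2-[(6-methoxy-2-oxo-2H-chromen-7-yl)oxy]acetate
Product: 14 7-{[2-ethoxy-2-(trimethylsilyloxy)ethenyl]oxy}-6-methoxy-2H-chromen-2-one, via lithium enolate 13 (not isolated)
Conditions: LiN(SiMe3)2, TMSCl (present from the start), THF, −78 °C; evaporate, take up in dry toluene, filter under Ar, use crude
Reagents that add atoms: chlorotrimethylsilane, C[Si](C)(C)Cl
Why: Kinetic deprotonation of the α-aryloxy ester by the hindered amide with in situ silyl quench traps the enolate on oxygen as the ketene silyl acetal before it can add to the coumarin of a second molecule.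

Step 8
Reactants: 9 4-(benzyloxy)-2-bromo-3-methoxy-6-(trimethylsilyl)phenyl trifluoromethanesulfonate, 14 7-{[2-ethoxy-2-(trimethylsilyloxy)ethenyl]oxy}-6-methoxy-2H-chromen-2-one, 15 N,N-dimethylformamide
Product: 21 7-(benzyloxy)-5-bromo-6-methoxy-3-[(6-methoxy-2-oxo-2H-chromen-7-yl)oxy]-2H-chromen-2-one, via aryne 16 (not isolated), via benzoxete 17 (not isolated), via quinone methide 18 (not isolated), via phenoxide adduct 19 (not isolated), via aminodihydrocoumarin 20 (not isolated)
Conditions: 14 (1.5 equiv), anhydrous CsF (4 equiv), DMF (solvent), 0 °C to rt; then 50 °C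
Reagents that add atoms: none
Why: Proposed new method: fluoride removes the silyl group of 9 and triflate departs to give aryne 16; the carbonyl oxygen of 15 attacks the aryne carbon remote from bromine, the aryl anion formed beside the halogen closes onto the iminium carbon (formal [2+2] addition, expected to be faster than loss of bromide) to give benzoxete 17, and electrocyclic opening of the four-membered ring gives the aminomethylene ortho-quinone methide 18. The ester enolate set free from 14 by fluoride (or 14 itself, in a Mukaiyama–Mannich manner) adds through carbon to the exocyclic carbon of 18 to form C3–C4, phenoxide 19 closes the pyranone by 6-exo-trig attack on the ethyl ester (O1–C2) to give 20, and E1cB loss of dimethylamine on warming gives the C3=C4 bond. The closest known reaction type is the three-component coupling of arynes, dimethylformamide and active methylene compounds such as malonates and β-keto esters to coumarins; what is new is a simple α-aryloxy ester as the carbon partner, which CsF cannot deprotonate and which is therefore supplied as its ketene silyl acetal. No stereocentre remains, because the two of 20 are erased by the elimination. The step needs one direction of addition to the aryne: the inductive pull of bromine, reinforced by the buttressing methoxy group, places the developing negative charge on the carbon beside bromine, so O1 lands on C8a and C4 on C4a. Dimethylformamide as solvent should capture the aryne ahead of the enolate.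

Step 9
Reactants: 21 7-(benzyloxy)-5-bromo-6-methoxy-3-[(6-methoxy-2-oxo-2H-chromen-7-yl)oxy]-2H-chromen-2-one
Product: 22 7-hydroxy-6-methoxy-3-[(6-methoxy-2-oxo-2H-chromen-7-yl)oxy]-2H-chromen-2-one (target)
Conditions: H2 (1 atm), 10% Pd/C, NaOAc, EtOAc–EtOH, rt; stop after uptake of two equivalents of H2
Reagents that add atoms: none
Why: Heterogeneous Pd-catalysed hydrogenolysis cleaves the aryl C–Br bond (NaOAc takes up HBr) and the benzylic C–O bond, both expected to be faster than saturation of the coumarin C3=C4 bonds.

**Compound list**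

1 | 4-(benzyloxy)-3-methoxybenzaldehyde | COc1cc(C=O)ccc1OCc1ccccc1 | starting material
2 | 4-(benzyloxy)-3-methoxyphenyl formate | COc1cc(OC=O)ccc1OCc1ccccc1 | intermediate
3 | 4-(benzyloxy)-3-methoxyphenol | COc1cc(O)ccc1OCc1ccccc1 | intermediate
4 | 4-(benzyloxy)-2-iodo-5-methoxyphenol | COc1cc(O)c(I)cc1OCc1ccccc1 | intermediate
5 | 4-(benzyloxy)-2-bromo-6-iodo-3-methoxyphenol | COc1c(OCc2ccccc2)cc(I)c(O)c1Br | intermediate
6 | [4-(benzyloxy)-2-bromo-6-iodo-3-methoxyphenoxy]trimethylsilane | COc1c(OCc2ccccc2)cc(I)c(O[Si](C)(C)C)c1Br | intermediate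
7 | [5-(benzyloxy)-3-bromo-4-methoxy-2-(trimethylsilyloxy)phenyl]lithium | COc1c(OCc2ccccc2)cc([Li])c(O[Si](C)(C)C)c1Br | intermediate
8 | lithium 4-(benzyloxy)-2-bromo-3-methoxy-6-(trimethylsilyl)phenoxide | [Li+].[O-]c1c(Br)c(OC)c(OCc2ccccc2)cc1[Si](C)(C)C | intermediate
9 | 4-(benzyloxy)-2-bromo-3-methoxy-6-(trimethylsilyl)phenyl trifluoromethanesulfonate | COc1c(OCc2ccccc2)cc([Si](C)(C)C)c(OS(=O)(=O)C(F)(F)F)c1Br | intermediate
10 | scopoletin (7-hydroxy-6-methoxy-2H-chromen-2-one) | COc1cc2ccc(=O)oc2cc1O | starting material
11 | ethyl bromoacetate | CCOC(=O)CBr | starting material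
12 | ethyl 2-[(6-methoxy-2-oxo-2H-chromen-7-yl)oxy]acetate | CCOC(=O)COc1cc2oc(=O)ccc2cc1OC | intermediate
13 | lithium 1-ethoxy-2-[(6-methoxy-2-oxo-2H-chromen-7-yl)oxy]ethen-1-olate | [Li+].CCOC([O-])=COc1cc2oc(=O)ccc2cc1OC | intermediate
14 | 7-{[2-ethoxy-2-(trimethylsilyloxy)ethenyl]oxy}-6-methoxy-2H-chromen-2-one | CCOC(O[Si](C)(C)C)=COc1cc2oc(=O)ccc2cc1OC | intermediate
15 | N,N-dimethylformamide | CN(C)C=O | starting material
16 | 5-(benzyloxy)-3-bromo-4-methoxybenzyne (1,2-didehydrobenzene) | COC1=C(Br)C#CC=C1OCc1ccccc1 | intermediate
17 | 5-(benzyloxy)-3-bromo-4-methoxy-N,N-dimethyl-2H-benzo[b]oxet-2-amine | COc1c(OCc2ccccc2)cc2OC(N(C)C)c2c1Br | intermediate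
18 | 3-(benzyloxy)-5-bromo-6-[(dimethylamino)methylidene]-4-methoxycyclohexa-2,4-dien-1-one | COC1=C(Br)C(=CN(C)C)C(=O)C=C1OCc1ccccc1 | intermediate
19 | cesium 5-(benzyloxy)-3-bromo-2-{1-(dimethylamino)-3-ethoxy-2-[(6-methoxy-2-oxo-2H-chromen-7-yl)oxy]-3-oxopropyl}-4-methoxyphenoxide | [Cs+].CCOC(=O)C(Oc1cc2oc(=O)ccc2cc1OC)C(N(C)C)c1c([O-])cc(OCc2ccccc2)c(OC)c1Br | intermediate
20 | 7-(benzyloxy)-5-bromo-4-(dimethylamino)-6-methoxy-3-[(6-methoxy-2-oxo-2H-chromen-7-yl)oxy]-3,4-dihydro-2H-chromen-2-one | COc1c(OCc2ccccc2)cc2OC(=O)C(Oc3cc4oc(=O)ccc4cc3OC)C(N(C)C)c2c1Br | intermediate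
21 | 7-(benzyloxy)-5-bromo-6-methoxy-3-[(6-methoxy-2-oxo-2H-chromen-7-yl)oxy]-2H-chromen-2-one | COc1c(OCc2ccccc2)cc2oc(=O)c(Oc3cc4oc(=O)ccc4cc3OC)cc2c1Br | intermediate
22 | 7-hydroxy-6-methoxy-3-[(6-methoxy-2-oxo-2H-chromen-7-yl)oxy]-2H-chromen-2-one | COc1cc2cc(Oc3cc4oc(=O)ccc4cc3OC)c(=O)oc2cc1O | target

**Step count**

Total: 9 steps. Longest linear sequence: 7 steps (steps 1, 2, 3, 4, 5, 8, 9); the unit B branch is steps 6 and 7.

**Steps most likely to fail**

1. Step 8 (proposed new method). The fluoride-released enolate may be protonated or may self-condense, may add directly to the aryne or to the coumarin of another molecule before the quinone methide is there, and the final loss of dimethylamine may stall. This weakness also covers the handling of the moisture-sensitive ketene acetal from step 7. The fallback sets out from 9 and 12, uses known chemistry and returns at 21. Triflate 9 would be treated with CsF in dimethylformamide and then with water, the known two-component insertion and hydrolysis, to give 4-(benzyloxy)-6-bromo-2-hydroxy-5-methoxybenzaldehyde F1. Ester 12 would be hydrolysed (LiOH, THF–H2O, then HCl, which recloses any opened lactone) to 2-[(6-methoxy-2-oxo-2H-chromen-7-yl)oxy]acetic acid F2. A Perkin condensation of F1 with F2 (Ac2O, Et3N, 110 °C) would then give 21.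

2. Step 5. Bromine–lithium exchange at the bromine flanked by two oxygen substituents may compete with iodine–lithium exchange, and the silyl shift may be incomplete before the triflating agent is added. The fallback sets out from 6 and returns at 9. Iodine–magnesium exchange with i-PrMgCl·LiCl (THF, −40 °C), which leaves aryl bromides untouched, followed by TMSCl at rt would give [4-(benzyloxy)-2-bromo-3-methoxy-6-(trimethylsilyl)phenoxy]trimethylsilane F3. Methanolysis of the O–Si bond (K2CO3, MeOH) would give 4-(benzyloxy)-2-bromo-3-methoxy-6-(trimethylsilyl)phenol F4, and separate triflation (Tf2O, pyridine, CH2Cl2, 0 °C) would give 9.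

3. Step 9. Hydrogen may be added across the C3'=C4' bond of unit B, or the reaction may stop after only one of the two hydrogenolyses. The fallback sets out from 21 and returns at 22 without heterogeneous hydrogenation. Homogeneous formate reduction of the aryl bromide (Pd(OAc)2, PPh3, HCO2H, Et3N, DMF, 80 °C) would give 7-(benzyloxy)-6-methoxy-3-[(6-methoxy-2-oxo-2H-chromen-7-yl)oxy]-2H-chromen-2-one F5. Cleavage of the benzyl ether with BCl3 and pentamethylbenzene (CH2Cl2, −78 °C), which spares the methyl ethers and the lactones, would then give 22.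

**Further compounds**

F1 | step 8 | 4-(benzyloxy)-6-bromo-2-hydroxy-5-methoxybenzaldehyde | COc1c(OCc2ccccc2)cc(O)c(C=O)c1Br
F2 | step 8 | 2-[(6-methoxy-2-oxo-2H-chromen-7-yl)oxy]acetic acid | OC(=O)COc1cc2oc(=O)ccc2cc1OC
F3 | step 5 | [4-(benzyloxy)-2-bromo-3-methoxy-6-(trimethylsilyl)phenoxy]trimethylsilane | COc1c(OCc2ccccc2)cc([Si](C)(C)C)c(O[Si](C)(C)C)c1Br
F4 | step 5 | 4-(benzyloxy)-2-bromo-3-methoxy-6-(trimethylsilyl)phenol | COc1c(OCc2ccccc2)cc([Si](C)(C)C)c(O)c1Br
F5 | step 9 | 7-(benzyloxy)-6-methoxy-3-[(6-methoxy-2-oxo-2H-chromen-7-yl)oxy]-2H-chromen-2-one | COc1cc2cc(Oc3cc4oc(=O)ccc4cc3OC)c(=O)oc2cc1OCc1ccccc1
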